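**Retrosynthetic overview**

- The target comes from its tert-butyl ester, which is cut at the C6=C7 E-alkene by olefin cross-metathesis into a vinyl β-hydroxy ester (C1–C6, 16 non-hydrogen atoms) and a terminal-alkene acylpyranone (C7–C12 plus ring, 18 non-hydrogen atoms).
- The acylpyranone comes from (6R)-6-methyloxane-2,4-dione and (4R)-4-methylhept-6-enoic acid by DCC/DMAP O-acylation and O-to-C acyl shift.
- The only ring, the dihydropyranone, is formed first (Claisen condensation of methyl (R)-3-hydroxybutanoate with tert-butyl acetate, then lactonisation) and is carried intact.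
- The heptenoic acid comes from (R)-3-bromo-2-methylpropan-1-ol: Kumada vinylation on one arm, iodide/lithioacetonitrile two-carbon extension and nitrile hydrolysis on the other.
- The vinyl hydroxy ester comes from (S)-2-methylbutan-1-ol: Wittig, Sharpless epoxidation (sets C4), anti-selective vinyl cuprate opening at C2 (sets C5), then CH2OH to CO2H.

Assumption: β-tricarbonyl units are drawn in the enol form used in the target SMILES.

**Route**

Step 1
Reactants: 1 methyl (3R)-3-hydroxybutanoate; 2 tert-butyl acetate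
Product: 4 tert-butyl (5R)-5-hydroxy-3-oxohexanoate, via lithium enolate of tert-butyl acetate 3 (not isolated)
Conditions: LiN(i-Pr)2 (3.5 equiv), 2 (3.6 equiv), THF, −78 °C; then 1, −78 → −20 °C; aq. HCl quench
Reagents that add atoms: none
Why: Crossed Claisen condensation in which the excess ester enolate first deprotonates the hydroxyl and then attacks the methyl ester, the product being shielded as its enolate, while the carbinol stereocentre (future ring C6, R) comes unchanged from the chiral pool.

Step 2
Reactants: 4 tert-butyl (5R)-5-hydroxy-3-oxohexanoate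
Product: 6 (6R)-6-methyloxane-2,4-dione, via (5R)-5-hydroxy-3-oxohexanoic acid 5 (not isolated)
Conditions: CF3CO2H/CH2Cl2 (1:4), 0 °C → rt; evaporate, crystallise
Reagents that add atoms: none
Why: Acidolysis of the tert-butyl ester followed by spontaneous 6-exo lactonisation of the δ-hydroxy β-keto acid closes the only ring of the target without touching the stereocentre.

Step 3
Reactants: 7 (2R)-3-bromo-2-methylpropan-1-ol
Product: 8 [(2R)-3-bromo-2-methylpropoxy](tert-butyl)dimethylsilane
Conditions: TBSCl, imidazole, DMF, 0 °C → rt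
Reagents that add atoms: tert-butyldimethylsilyl chloride, CC(C)(C)[Si](C)(C)Cl
Why: Standard silyl ether protection of the primary alcohol so that the bromide can be converted into a Grignard reagent.

Step 4
Reactants: 8 [(2R)-3-bromo-2-methylpropoxy](tert-butyl)dimethylsilane
Product: 10 tert-butyl(dimethyl){[(2S)-2-methylpent-4-en-1-yl]oxy}silane, via alkylmagnesium bromide 9 (not isolated)
Conditions: Mg, THF, 40 °C; then CH2=CHBr (1.5 equiv), NiCl2(dppp) (2 mol%), THF, 0 °C → rt
Reagents that add atoms: vinyl bromide, C=CBr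
Why: Kumada–Corriu cross-coupling of the primary alkylmagnesium bromide with vinyl bromide builds the allyl arm; the stereocentre is not involved and only its descriptor changes (R to S) through CIP priorities.

Step 5
Reactants: 10 tert-butyl(dimethyl){[(2S)-2-methylpent-4-en-1-yl]oxy}silane
Product: 11 (2S)-2-methylpent-4-en-1-ol
Conditions: p-TsOH·H2O (5 mol%), MeOH, rt
Reagents that add atoms: none
Why: Acid-catalysed methanolysis removes the primary silyl ether and leaves the terminal alkene alone.

Step 6
Reactants: 11 (2S)-2-methylpent-4-en-1-ol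
Product: 12 (4S)-5-iodo-4-methylpent-1-ene
Conditions: I2, PPh3, imidazole, CH2Cl2, 0 °C → rt
Reagents that add atoms: iodine, II
Why: Appel-type iodination by SN2 displacement of the alkoxyphosphonium ion at the primary carbon, with the adjacent stereocentre untouched.

Step 7
Reactants: 12 (4S)-5-iodo-4-methylpent-1-ene; 13 acetonitrile
Product: 15 (4R)-4-methylhept-6-enenitrile, via lithioacetonitrile 14 (not isolated)
Conditions: n-BuLi (3.0 equiv), 13 (3.2 equiv), THF, −78 °C, 30 min; then 12 (1 equiv), −78 °C → rt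
Reagents that add atoms: none
Why: SN2 alkylation of the small, strongly nucleophilic lithioacetonitrile by the primary iodide adds the two-carbon arm at the nitrile oxidation level; the excess nucleophile suppresses double alkylation, and the unchanged stereocentre is now R by CIP priorities.

Step 8
Reactants: 15 (4R)-4-methylhept-6-enenitrile
Product: 16 (4R)-4-methylhept-6-enoic acid
Conditions: KOH (5 equiv), EtOH/H2O (2:1), reflux, 24 h; then aq. HCl to pH 2
Reagents that add atoms: potassium hydroxide, [K+].[OH-]; water, O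
Why: Base hydrolysis of the nitrile through the primary amide gives the carboxylate with loss of ammonia; the stereocentre is not α to the nitrile and cannot epimerise, and the isolated terminal alkene does not migrate in aqueous hydroxide.

Step 9
Reactants: 16 (4R)-4-methylhept-6-enoic acid; 6 (6R)-6-methyloxane-2,4-dione
Product: 18 (6R)-4-hydroxy-6-methyl-3-[(4R)-4-methylhept-6-enoyl]-5,6-dihydro-2H-pyran-2-one, via enol ester 17 (not isolated)
Conditions: DCC (1.1 equiv), DMAP (1.2 equiv), CH2Cl2, 0 °C → rt, 16 h; dilute HCl wash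
Reagents that add atoms: none
Why: Steglich-type O-acylation of the acidic dione enol followed by DMAP-mediated 1,3 O-to-C acyl migration (Fries-type) gives the hydrogen-bonded 3-acyl-4-hydroxy tautomer as the thermodynamic product with both stereocentres untouched.

Step 10
Reactants: 19 (2S)-2-methylbutan-1-ol
Product: 21 ethyl (2E,4S)-4-methylhex-2-enoate, via (2S)-2-methylbutanal 20 (not isolated)
Conditions: TEMPO (10 mol%), PhI(OAc)2 (1.1 equiv), CH2Cl2, rt; then Ph3P=CHCO2Et (1.3 equiv), rt
Reagents that add atoms: ethyl 2-(triphenyl-λ5-phosphanylidene)acetate, CCOC(=O)C=P(c1ccccc1)(c1ccccc1)c1ccccc1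
Why: One-pot nitroxyl-catalysed alcohol oxidation and Wittig olefination avoids isolating the volatile, epimerisable α-branched aldehyde, and the stabilised ylide gives the E-enoate.

Step 11
Reactants: 21 ethyl (2E,4S)-4-methylhex-2-enoate
Product: 22 (2E,4S)-4-methylhex-2-en-1-ol
Conditions: i-Bu2AlH (2.3 equiv), CH2Cl2, −78 °C; aq. KNaC4H4O6
Reagents that add atoms: none
Why: 1,2-Reduction of the conjugated ester by the aluminium hydride at low temperature gives the E-allylic alcohol without conjugate reduction.

Step 12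
Reactants: 22 (2E,4S)-4-methylhex-2-en-1-ol
Product: 23 [(2R,3R)-3-[(2S)-butan-2-yl]oxiran-2-yl]methanol
Conditions: Ti(Oi-Pr)4 (10 mol%), D-(−)-diethyl tartrate (12 mol%), t-BuOOH (2 equiv), 4 Å molecular sieves, CH2Cl2, −20 °C
Reagents that add atoms: tert-butyl hydroperoxide, CC(C)(C)OO
Why: Sharpless asymmetric epoxidation under reagent control, in which the D-(−)-tartrate catalyst delivers oxygen to the alkene face that gives the (2R,3R)-epoxide and so fixes the future C4 (R) carbinol centre.

Step 13
Reactants: 23 [(2R,3R)-3-[(2S)-butan-2-yl]oxiran-2-yl]methanol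
Product: 24 (2S,3R,4S)-2-ethenyl-4-methylhexane-1,3-diol
Conditions: CH2=CHMgBr (4 equiv), CuBr·SMe2 (20 mol%), THF/Et2O, −30 → 0 °C
Reagents that add atoms: vinylmagnesium bromide, C=C[Mg]Br
Why: Copper-catalysed SN2 opening of the 2,3-epoxy alcohol by the vinyl Grignard reagent occurs at C2, away from the α-branched C3, with inversion, so the anti 2-vinyl-1,3-diol results and the future C5 centre is set.

Step 14
Reactants: 24 (2S,3R,4S)-2-ethenyl-4-methylhexane-1,3-diol
Product: 26 (2R,3R,4S)-2-ethenyl-3-hydroxy-4-methylhexanoic acid, via hydroxy aldehyde 25 (not isolated)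
Conditions: TEMPO (20 mol%), PhI(OAc)2 (2.5 equiv), MeCN/H2O (1:1), 0 °C → rt
Reagents that add atoms: water, O
Why: Nitroxyl-catalysed oxidation in aqueous acetonitrile takes the primary alcohol through the aldehyde hydrate to the acid while the hindered secondary alcohol is spared, and the weakly acidic medium keeps the α-vinyl centre from epimerising or moving into conjugation.

Step 15
Reactants: 26 (2R,3R,4S)-2-ethenyl-3-hydroxy-4-methylhexanoic acid
Product: 27 tert-butyl (2R,3R,4S)-2-ethenyl-3-hydroxy-4-methylhexanoate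
Conditions: Cl3CC(=NH)Ot-Bu (2 equiv), CH2Cl2/cyclohexane, rt
Reagents that add atoms: tert-butyl 2,2,2-trichloroacetimidate, CC(C)(C)OC(=N)C(Cl)(Cl)Cl
Why: Esterification by the trichloroacetimidate, which the carboxylic acid itself protonates to release a tert-butyl cation equivalent, whereas the secondary alcohol would need a Lewis acid and stays free.

Step 16
Reactants: 27 tert-butyl (2R,3R,4S)-2-ethenyl-3-hydroxy-4-methylhexanoate; 18 (6R)-4-hydroxy-6-methyl-3-[(4R)-4-methylhept-6-enoyl]-5,6-dihydro-2H-pyran-2-one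
Product: 28 tert-butyl (2R,3R,4S)-3-hydroxy-2-[(1E,4R)-7-[(6R)-4-hydroxy-6-methyl-2-oxo-5,6-dihydro-2H-pyran-3-yl]-4-methyl-7-oxohept-1-en-1-yl]-4-methylhexanoate
Conditions: 27 (1 equiv), 18 (2 equiv), RuCl2(H2IMes)(=CH–C6H4-2-Oi-Pr) (second-generation Hoveyda–Grubbs catalyst, 2 × 5 mol%), 1,4-benzoquinone (10 mol%), CH2Cl2, 40 °C
Reagents that add atoms: none
Why: Olefin cross-metathesis in which the unhindered terminal alkene of 18 (in excess, its homodimer re-enters the cycle) couples with the allylically branched vinyl group of 27, which does not homodimerise, and reversible metathesis gives the E-alkene while benzoquinone suppresses ruthenium hydride alkene migration.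

Step 17
Reactants: 28 tert-butyl (2R,3R,4S)-3-hydroxy-2-[(1E,4R)-7-[(6R)-4-hydroxy-6-methyl-2-oxo-5,6-dihydro-2H-pyran-3-yl]-4-methyl-7-oxohept-1-en-1-yl]-4-methylhexanoate
Product: 29 (2R,3R,4S)-3-hydroxy-2-[(1E,4R)-7-[(6R)-4-hydroxy-6-methyl-2-oxo-5,6-dihydro-2H-pyran-3-yl]-4-methyl-7-oxohept-1-en-1-yl]-4-methylhexanoic acid
Conditions: CF3CO2H/CH2Cl2 (1:4), 0 °C → rt
Reagents that add atoms: none
Why: Acidolysis of the tert-butyl ester with loss of isobutene, under which the secondary alcohol, the E-alkene and the acylpyranone are stable, releases the target acid.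

**Compound list**

1 | methyl (3R)-3-hydroxybutanoate | C[C@@H](O)CC(=O)OC | starting material
2 | tert-butyl acetate | CC(=O)OC(C)(C)C | starting material
3 | lithium enolate of tert-butyl acetate (lithium 1-tert-butoxyethenolate) | C=C(O[Li])OC(C)(C)C | intermediate
4 | tert-butyl (5R)-5-hydroxy-3-oxohexanoate | C[C@@H](O)CC(=O)CC(=O)OC(C)(C)C | intermediate
5 | (5R)-5-hydroxy-3-oxohexanoic acid | C[C@@H](O)CC(=O)CC(=O)O | intermediate
6 | (6R)-6-methyloxane-2,4-dione | C[C@@H]1CC(=O)CC(=O)O1 | intermediate
7 | (2R)-3-bromo-2-methylpropan-1-ol | BrC[C@H](C)CO | starting material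
8 | [(2R)-3-bromo-2-methylpropoxy](tert-butyl)dimethylsilane | BrC[C@H](C)CO[Si](C)(C)C(C)(C)C | intermediate
9 | {(2R)-3-[tert-butyl(dimethyl)silyl]oxy-2-methylpropyl}magnesium bromide | Br[Mg]C[C@H](C)CO[Si](C)(C)C(C)(C)C | intermediate
10 | tert-butyl(dimethyl){[(2S)-2-methylpent-4-en-1-yl]oxy}silane | C=CC[C@H](C)CO[Si](C)(C)C(C)(C)C | intermediate
11 | (2S)-2-methylpent-4-en-1-ol | C=CC[C@H](C)CO | intermediate
12 | (4S)-5-iodo-4-methylpent-1-ene | C=CC[C@H](C)CI | intermediate
13 | acetonitrile | CC#N | starting material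
14 | lithioacetonitrile ((cyanomethyl)lithium) | [Li]CC#N | intermediate
15 | (4R)-4-methylhept-6-enenitrile | C=CC[C@H](C)CCC#N | intermediate
16 | (4R)-4-methylhept-6-enoic acid | C=CC[C@H](C)CCC(=O)O | intermediate
17 | (6R)-6-methyl-2-oxo-5,6-dihydro-2H-pyran-4-yl (4R)-4-methylhept-6-enoate | C=CC[C@H](C)CCC(=O)OC1=CC(=O)O[C@H](C)C1 | intermediate
18 | (6R)-4-hydroxy-6-methyl-3-[(4R)-4-methylhept-6-enoyl]-5,6-dihydro-2H-pyran-2-one | C=CC[C@H](C)CCC(=O)C1=C(O)C[C@@H](C)OC1=O | intermediate
19 | (2S)-2-methylbutan-1-ol | CC[C@H](C)CO | starting material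
20 | (2S)-2-methylbutanal | CC[C@H](C)C=O | intermediate
21 | ethyl (2E,4S)-4-methylhex-2-enoate | CC[C@H](C)/C=C/C(=O)OCC | intermediate
22 | (2E,4S)-4-methylhex-2-en-1-ol | CC[C@H](C)/C=C/CO | intermediate
23 | [(2R,3R)-3-[(2S)-butan-2-yl]oxiran-2-yl]methanol | CC[C@H](C)[C@H]1O[C@@H]1CO | intermediate
24 | (2S,3R,4S)-2-ethenyl-4-methylhexane-1,3-diol | CC[C@H](C)[C@@H](O)[C@@H](C=C)CO | intermediate
25 | (2R,3R,4S)-2-ethenyl-3-hydroxy-4-methylhexanal | CC[C@H](C)[C@@H](O)[C@@H](C=C)C=O | intermediate
26 | (2R,3R,4S)-2-ethenyl-3-hydroxy-4-methylhexanoic acid | CC[C@H](C)[C@@H](O)[C@@H](C=C)C(=O)O | intermediate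
27 | tert-butyl (2R,3R,4S)-2-ethenyl-3-hydroxy-4-methylhexanoate | CC[C@H](C)[C@@H](O)[C@@H](C=C)C(=O)OC(C)(C)C | intermediate
28 | tert-butyl (2R,3R,4S)-3-hydroxy-2-[(1E,4R)-7-[(6R)-4-hydroxy-6-methyl-2-oxo-5,6-dihydro-2H-pyran-3-yl]-4-methyl-7-oxohept-1-en-1-yl]-4-methylhexanoate | CC[C@H](C)[C@@H](O)[C@@H](/C=C/C[C@H](C)CCC(=O)C1=C(O)C[C@@H](C)OC1=O)C(=O)OC(C)(C)C | intermediate
29 | (2R,3R,4S)-3-hydroxy-2-[(1E,4R)-7-[(6R)-4-hydroxy-6-methyl-2-oxo-5,6-dihydro-2H-pyran-3-yl]-4-methyl-7-oxohept-1-en-1-yl]-4-methylhexanoic acid (CNP0137396.1) | CC[C@H](C)[C@@H](O)[C@@H](/C=C/C[C@H](C)CCC(=O)C1=C(O)C[C@@H](C)OC1=O)C(=O)O | target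

**Step count and risks**

Total step count: 17.
Longest linear sequence: 9 steps (steps 3, 4, 5, 6, 7, 8, 9, 16, 17).

Steps most likely to fail:

Step 16 (cross-metathesis). The acidic, chelating acylpyranone of 18 may sequester ruthenium, and the vinyl group of 27 is hindered. The fallback reverses the order of the two unions. It sets out from 27 and 16: the ester 27 is cross-metathesised with the simple acid 16 (2 equiv, same ruthenium catalyst and benzoquinone, CH2Cl2, 40 °C) to give (4R,6E,8R,9R,10S)-8-(tert-butoxycarbonyl)-9-hydroxy-4,10-dimethyldodec-6-enoic acid F1. F1 is then joined to dione 6 by the DCC/DMAP acylation and acyl shift of step 9, where the acidic dione enol outcompetes the hindered secondary hydroxyl. This comes back to the route at 28.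

Step 13 (regiochemistry of epoxide opening). Attack at C3 would give the 1,2-diol. The fallback moves the carbon to the acid oxidation level before the opening. It sets out from 23, which is oxidised (RuCl3·xH2O cat., NaIO4, CCl4/MeCN/H2O) to (2S,3R)-3-[(2S)-butan-2-yl]oxirane-2-carboxylic acid F2. F2 is deprotonated with n-BuLi (1 equiv, Et2O, −78 °C) and then opened by (CH2=CH)2CuLi (Et2O, −40 °C) at the carbon α to the carboxylate with inversion. This comes back to the route at 26 and also bypasses the oxidation of step 14.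

Step 7 (alkylation of a β-branched iodide by lithioacetonitrile). Slow substitution, E2 elimination or double alkylation of the nitrile may limit the yield. The fallback uses a soft, heat-tolerant malonate nucleophile and goes straight to the acid oxidation level. It sets out from 12, which alkylates dimethyl malonate (NaH, DMF, 60 °C) to give dimethyl 2-[(2S)-2-methylpent-4-en-1-yl]propanedioate F3. Saponification (KOH, aq. EtOH) gives 2-[(2S)-2-methylpent-4-en-1-yl]propanedioic acid F4, which is decarboxylated neat at 150 °C. This comes back to the route at 16, bypassing 15 and step 8.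

**Further compounds**

F1 | step 16 | (4R,6E,8R,9R,10S)-8-(tert-butoxycarbonyl)-9-hydroxy-4,10-dimethyldodec-6-enoic acid | CC[C@H](C)[C@@H](O)[C@@H](/C=C/C[C@H](C)CCC(=O)O)C(=O)OC(C)(C)C
F2 | step 13 | (2S,3R)-3-[(2S)-butan-2-yl]oxirane-2-carboxylic acid | CC[C@H](C)[C@H]1O[C@@H]1C(=O)O
F3 | step 7 | dimethyl 2-[(2S)-2-methylpent-4-en-1-yl]propanedioate | C=CC[C@H](C)CC(C(=O)OC)C(=O)OC
F4 | step 7 | 2-[(2S)-2-methylpent-4-en-1-yl]propanedioic acid | C=CC[C@H](C)CC(C(=O)O)C(=O)O
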